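A flask that slows is easily read as a flask short of incoming ligand, and Tuesday's run warns against that reading.

| flask | starting complex | incoming ligand | scavenger | protic impurity | remark | time |
|---|---|---|---|---|---|---|
| Tuesday's | 0.075 M | 0.040 M | 0.025 M | 0.010 M | run made earlier |  |
| beta | 0.050 M | 0.0400 M | 0.0250 M | 0.0100 M |  | 2.0 h |
| theta | 0.050 M | 0.0750 M | 0.0250 M | 0.0100 M |  | 2.0 h |
| alpha | 0.050 M | 0.125 M | 0.0250 M | 0.0100 M |  | 2.0 h |

- Tuesday's (time / min: complex with two exchanged / %, complex with one exchanged / %): 1.50: 0, 5.7; 5.00: 2.4, 10.2; 8.00: 3.1, 13.0; 12.0: 5.8, 14.8; 20.0: 6.8, 17.2; 25.0: 9.4, 19.6

(readings scatter by 1 percentage point)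

- no earlier run changes the charge of incoming ligand; that part of a forecast is a guess

1. complex with two exchanged at the end, in percent of the starting complex charged, for each flask in turn (beta, theta, alpha)

I read the table by one count: exchange events per starting complex charged, with the complex with one exchanged counted once and the complex with two exchanged twice. On Tuesday's run the count stood at 5.70% at 1.50 min, 19.2% at 8.00 min, 26.4% at 12.0 min and 38.4% at 25.0 min. Reading those rows in pairs, it gained 14 percentage points over the earlier pair and 12 points over the later one, which took twice as long.

Yet the incoming ligand charged on Tuesday's run was 53.3% of the starting complex, so by these readings 15 points of it was still outside the complexes at the last row. The scavenger charge on that run was 33.3%, and the last count stands 5.1 points past that.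

I therefore assumed that the scavenger takes one leaving ligand per event, and I treated it as the limiting reagent of clean exchange. In my reckoning the crossing lies where the ligand charge equals the scavenger charge, and beta, theta and alpha all stand above it; in these flasks the scavenger charge, which I call the allowance, is 50.0% of the starting complex. Past the allowance I used the overrun share, the part of the ligand surplus over the scavenger that became further events, read as 0.253 from the last row of Tuesday's run, a rough reading.

As fractions of the starting complex, the surpluses are 0.300 in beta, 1.00 in theta and 2.00 in alpha. Taking the complex with one exchanged at its last reading on Tuesday's run, I reckoned 19.0% for beta, 27.9% for theta and 40.5% for alpha.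

The forecast said 20%, 50% and 78%, above mine in theta and alpha, with the words “ligand is in excess” for alpha.

The flasks ended at 21.2% in beta, 35.4% in theta and 56.3% in alpha.

    protic impurity + starting complex → quenched substrate (k = 130 M⁻¹ h⁻¹)
    starting complex → decomposition product (k = 0.00100 h⁻¹)
    scavenger + leaving ligand → scavenged by-product (k = 2000 M⁻¹ h⁻¹)
    leaving ligand + incoming ligand ⇌ idle adduct, settled at all times (K = 540 M⁻¹)
    complex with one exchanged + incoming ligand ⇌ leaving ligand + complex with two exchanged (K = 0.410, k = 120 M⁻¹ h⁻¹)
    starting complex + incoming ligand ⇌ leaving ligand + complex with one exchanged (K = 0.190, k = 59.0 M⁻¹ h⁻¹)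

At the end of beta the scavenger stood at 0.354% of its charge and the incoming ligand at 11.7% of its own. Theta's final count of 90.9% lies 41 points past the allowance, an overrun share of 0.409. Alpha's final count of 129% gives an overrun share of 0.393.

The numbers in the tables stem from a simulated flask on assumed constants, noise included.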